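(The earlier runs and the new flask come from a simulation with made-up constants; the scatter is artificial.)

Count what is missing.

| flask | G | Q | temperature | remark | time |
|---|---|---|---|---|---|
| blue | 0.10 M | 0.80 equiv | 75 °C | run made earlier |  |
| red | 0.15 M | 0.80 equiv | 105 °C | run made earlier |  |
| teal | 0.20 M | 0.40 equiv | 75 °C | run made earlier |  |
| south-east | 0.20 M | 0.800 equiv |  | at 130 °C until 4.0 min, from then on at 80 °C | 5.0 min |
| east | 0.20 M | 0.800 equiv | 130 °C |  | 5.0 min |
| south-west | 0.20 M | 0.800 equiv | 105 °C |  | 5.0 min |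
| north-west | 0.20 M | 0.800 equiv | 80 °C |  | 5.0 min |

| run | time / min | J / % | E / % | Z / % |
|---|---|---|---|---|
| blue | 12.0 | 16.1 | 43.8 | 2.1 |
| blue | 25.0 | 19.9 | 56.3 | 3.0 |
| blue | 40.0 | 22.9 | 63.0 | 2.6 |
| blue | 50.0 | 22.4 | 65.6 | 1.9 |
| blue | 60.0 | 22.7 | 66.6 | 2.8 |
| blue | 80.0 | 23.5 | 69.0 | 3.4 |
| blue | 90.0 | 23.7 | 69.6 | 2.8 |
| red | 1.00 | 13.4 | 40.9 | 2.0 |
| red | 3.00 | 13.6 | 68.7 | 2.4 |
| red | 5.00 | 12.4 | 75.2 | 2.6 |
| red | 8.00 | 12.6 | 76.8 | 1.1 |
| red | 15.0 | 12.2 | 78.0 | 1.4 |
| red | 20.0 | 12.6 | 77.8 | 2.7 |
| teal | 8.00 | 6.8 | 39.4 | 0.5 |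
| teal | 12.0 | 6.9 | 46.2 | 0.6 |
| teal | 25.0 | 7.6 | 56.9 | 0.3 |
| teal | 50.0 | 5.4 | 66.0 | 0.6 |
| teal | 90.0 | 3.0 | 72.3 | 0.5 |

(each reading ± 0.5 percentage points)

- the best flask by share of J in all that became J or E or Z; "all alike" if 1.5 percentage points covers them all (south-east / east / south-west / north-west / all alike)
- share of J in all that became J or E or Z, south-east
- share of J in all that became J or E or Z, east
- share of J in all that became J or E or Z, south-west
- share of J in all that became J or E or Z, north-west

- percent here means G units held: one E counts as two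

In the red run at 20.0 min, E has flattened, and J, E and Z together fall 6.90% short of the charge. Taking G as gone there, an unread species holds that gap. In the red run E is the large quantity, so the reckoning goes to the correction: how the small pool, J plus gap, divides. If J and the gap are equilibrated (thermodynamic rather than kinetic control), their quotient depends on temperature. The last readings give 6.08 in the blue run at 75 °C and 1.83 in the red run at 105 °C. A straight line in the logarithm, a coarse stand-in for van 't Hoff, gives 0.670 at 130 °C. With the red pool carried over, J's share in east comes to 8.86%.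

The weak link is the red gap, a difference of single readings, each with scatter 0.5 percentage points. Averaging the red readings from 8.00 min onwards gives J 12.5%, gap 8.27%, and E plus Z 79.3%. The quotient at 105 °C is then 1.51, so the pool quotient κ, J over gap at 130 °C, is 0.472. At 80 °C the same line gives 4.82.

With the red pool of 20.7% carried over unchanged, the reckoned shares are 7.74% for east, 13.6% for south-west and 17.8% for north-west. South-east has 1.00 min of cooling to move from the east value towards the cold one. This reckoning has no clock for that, so the midpoint is taken as a guess: 12.8%. North-west comes out first in this reckoning.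

The forecast gives 5% for south-east, 5% for east, 15% for south-west and 24% for north-west, with north-west first, and holds “so cooling changes nothing”.

The flasks give 11.2% for south-east, 6.71% for east, 13.7% for south-west and 19.7% for north-west, and north-west is first.

    G + Q → L (k = 0.0271 /M/s, Ea = 74.0 kJ/mol)
    L ⇌ J (K = 6.51, k = 0.0102 /s, Ea = 105 kJ/mol, ΔH = −59.0 kJ/mol)
    G + L → E (k = 0.135 /M/s, Ea = 60.0 kJ/mol)
    J ⇌ Z (K = 0.135, k = 0.00274 /s, Ea = 94.0 kJ/mol, ΔH = 9.00 kJ/mol)
    (constants at 80 °C)

East stays low because J returns to L: with that return taken away, its share is 60.7% instead of 6.71%. In east the gap is L, and the flask ends with J 5.97% beside L 11.1%, a quotient of 0.538 against the carried 0.472.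

A neighbour of east is charged with 1.40 equiv of Q. Its E 62.2% and Z 2.45% leave a pool of 35.4%, which 0.472 divides to give J 11.3%, a share of 14.9%. The computed answer is 16.1%.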